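## Retrosynthetic overview

1. The target is opened at the ester into (13R)-halim-1(10)-en-15-oic acid and 1,3-di-O-silylated glycerol (Steglich esterification, then acidic fluoride desilylation).
2. C13 comes from Noyori hydrogenation of an (E)-allylic alcohol, made by Negishi carboalumination of a terminal alkyne that is grown from a C13 aldehyde.
3. Ring A is closed second, by intramolecular McMurry coupling of a C1 aldehyde with the C10 ketone, which places the double bond at C1=C10.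
4. Key disconnection C9–C11: intermolecular Michael addition of the C9 enolate of a 2-methylcyclohexanone to methyl acrylate builds the quaternary centre.
5. Ring B is present from the start: (R)-(+)-pulegone supplies C5–C10, the C8 methyl stereocentre and, after Hosomi–Sakurai allylation of its isopropylidene carbon, C4 with the gem-dimethyl group and C1–C3.

Assumption: atoms carry halimane numbers (ring C1–C10, side chain C11–C15, methyls C16–C20), and the SMILES is read as 5S,8R,9R,13R.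

## Route

Step 1
Reactants: 1 (R)-(+)-pulegone; 2 allyltrimethylsilane
Product: 3 (5R)-5-methyl-2-(2-methylpent-4-en-2-yl)cyclohexan-1-one as a C-2 epimer mixture
Conditions: TiCl4 (1.2 equiv), CH2Cl2, −78 to 0 °C; then H2O
Reagents that add atoms: none
Why: Hosomi–Sakurai conjugate allylation puts the allyl group on the TiCl4-activated isopropylidene carbon, which becomes quaternary C4 carrying C3–C1, while the pulegone methyl centre (C8) is untouched and C5 forms as an epimer mixture on protonation.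

Step 2
Reactants: 3 (5R)-5-methyl-2-(2-methylpent-4-en-2-yl)cyclohexan-1-one
Product: 4 (2S,5R)-5-methyl-2-(2-methylpent-4-en-2-yl)cyclohexan-1-one
Conditions: KOH, EtOH–H2O, reflux; chromatography (cis isomer recycled)
Reagents that add atoms: none
Why: Base-mediated epimerisation α to the ketone equilibrates C5 to the diequatorial trans isomer (about 85:15, as in the menthone series), which sets C5 as S relative to the fixed C8 centre.

Step 3
Reactants: 4 (2S,5R)-5-methyl-2-(2-methylpent-4-en-2-yl)cyclohexan-1-one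
Product: 6 (3R,6S)-2,3-dimethyl-6-(2-methylpent-4-en-2-yl)cyclohexan-1-one as a C-2 epimer mixture, via lithium enolate 5 (not isolated)
Conditions: LiN(iPr)2 (1.1 equiv), THF, −78 °C; MeI, −78 to 0 °C
Reagents that add atoms: iodomethane (SMILES: CI)
Why: Kinetic enolate alkylation: the amide base deprotonates only the unhindered CH2 (the other α-carbon is a methine next to the quaternary carbon) and SN2 methylation installs C20 on C9, whose configuration is irrelevant because it is re-enolised in step 4.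

Step 4
Reactants: 6 (3R,6S)-2,3-dimethyl-6-(2-methylpent-4-en-2-yl)cyclohexan-1-one; 7 methyl acrylate
Product: 8 methyl 3-[(1R,3S,6R)-1,6-dimethyl-3-(2-methylpent-4-en-2-yl)-2-oxocyclohexyl]propanoate
Conditions: KOtBu (0.2 equiv), t-BuOH–THF, 0 °C to rt
Reagents that add atoms: none
Why: Base-catalysed intermolecular Michael addition, the fragment-joining step: only the tetrasubstituted C9 enolate can add, and chair-like axial attack on the conformer with the C5 tert-alkyl group and the C8 methyl equatorial puts the propanoate arm cis to C17 and H5, giving the 9R quaternary centre (about 5:1 expected, minor epimer removed by chromatography).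

Step 5
Reactants: 8 methyl 3-[(1R,3S,6R)-1,6-dimethyl-3-(2-methylpent-4-en-2-yl)-2-oxocyclohexyl]propanoate
Product: 9 (2R,3R,6S)-2-(3-hydroxypropyl)-2,3-dimethyl-6-(2-methylpent-4-en-2-yl)cyclohexan-1-ol as a C-1 epimer mixture
Conditions: LiAlH4, THF, 0 °C to reflux; then H2O, aq. NaOH
Reagents that add atoms: none
Why: Hydride reduction takes the ester to the primary alcohol and also reduces the hindered ketone to a carbinol whose configuration does not matter because step 8 reoxidises it.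

Step 6
Reactants: 9 (2R,3R,6S)-2-(3-hydroxypropyl)-2,3-dimethyl-6-(2-methylpent-4-en-2-yl)cyclohexan-1-ol
Product: 10 (2R,3R,6S)-2-{3-[(tert-butyldiphenylsilyl)oxy]propyl}-2,3-dimethyl-6-(2-methylpent-4-en-2-yl)cyclohexan-1-ol
Conditions: TBDPSCl (1.1 equiv), imidazole, CH2Cl2, 0 °C to rt
Reagents that add atoms: tert-butyl(chloro)diphenylsilane (SMILES: CC(C)(C)[Si](Cl)(c1ccccc1)c1ccccc1)
Why: Selective silyl ether formation: only the primary hydroxyl reacts, because the secondary one sits between a quaternary carbon and a carbon bearing a tert-alkyl group.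

Step 7
Reactants: 10 (2R,3R,6S)-2-{3-[(tert-butyldiphenylsilyl)oxy]propyl}-2,3-dimethyl-6-(2-methylpent-4-en-2-yl)cyclohexan-1-ol
Product: 12 4-[(1S,3R,4R)-3-{3-[(tert-butyldiphenylsilyl)oxy]propyl}-2-hydroxy-3,4-dimethylcyclohexyl]-4-methylpentan-1-ol, via alkylborane 11 (not isolated)
Conditions: 9-BBN (2.5 equiv), THF, 0 °C to rt; then NaOH, H2O2, 0 °C to rt
Reagents that add atoms: hydrogen peroxide (SMILES: OO)
Why: Hydroboration–oxidation: anti-Markovnikov addition of the bulky borane to the terminal alkene and oxidative C–B cleavage give the primary alcohol at C1 without touching the silyl ether.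

Step 8
Reactants: 12 4-[(1S,3R,4R)-3-{3-[(tert-butyldiphenylsilyl)oxy]propyl}-2-hydroxy-3,4-dimethylcyclohexyl]-4-methylpentan-1-ol
Product: 13 4-[(1S,3R,4R)-3-{3-[(tert-butyldiphenylsilyl)oxy]propyl}-3,4-dimethyl-2-oxocyclohexyl]-4-methylpentanal
Conditions: Dess–Martin periodinane (3 equiv), CH2Cl2, rt
Reagents that add atoms: none
Why: Dess–Martin oxidation gives the C1 aldehyde and restores the C10 ketone in one operation under non-basic conditions that do not epimerise C5.

Step 9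
Reactants: 13 4-[(1S,3R,4R)-3-{3-[(tert-butyldiphenylsilyl)oxy]propyl}-3,4-dimethyl-2-oxocyclohexyl]-4-methylpentanal
Product: 14 tert-butyldiphenyl{3-[(1R,2R,4aS)-1,2,5,5-tetramethyl-1,2,3,4,4a,5,6,7-octahydronaphthalen-1-yl]propoxy}silane
Conditions: TiCl3(DME)1.5, Zn(Cu), DME, reflux; 13 added slowly at high dilution
Reagents that add atoms: none
Why: Intramolecular McMurry coupling: low-valent titanium joins aldehyde carbon C1 to ketone carbon C10 as a pinacolate and deoxygenates it, so ring A closes with its double bond necessarily at C1=C10 and no stereocentre is touched.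

Step 10
Reactants: 14 tert-butyldiphenyl{3-[(1R,2R,4aS)-1,2,5,5-tetramethyl-1,2,3,4,4a,5,6,7-octahydronaphthalen-1-yl]propoxy}silane
Product: 15 3-[(1R,2R,4aS)-1,2,5,5-tetramethyl-1,2,3,4,4a,5,6,7-octahydronaphthalen-1-yl]propan-1-ol
Conditions: Bu4NF, THF, rt
Reagents that add atoms: none
Why: Fluoride-mediated desilylation frees the primary alcohol under conditions harmless to the trisubstituted alkene.

Step 11
Reactants: 15 3-[(1R,2R,4aS)-1,2,5,5-tetramethyl-1,2,3,4,4a,5,6,7-octahydronaphthalen-1-yl]propan-1-ol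
Product: 16 3-[(1R,2R,4aS)-1,2,5,5-tetramethyl-1,2,3,4,4a,5,6,7-octahydronaphthalen-1-yl]propanal
Conditions: Dess–Martin periodinane, CH2Cl2, rt
Reagents that add atoms: none
Why: Dess–Martin oxidation stops cleanly at the C13 aldehyde and leaves the alkene alone.

Step 12
Reactants: 16 3-[(1R,2R,4aS)-1,2,5,5-tetramethyl-1,2,3,4,4a,5,6,7-octahydronaphthalen-1-yl]propanal
Product: 17 (1R,2R,4aS)-1-(but-3-yn-1-yl)-1,2,5,5-tetramethyl-1,2,3,4,4a,5,6,7-octahydronaphthalene
Conditions: dimethyl (1-diazo-2-oxopropyl)phosphonate, K2CO3, MeOH, 0 °C to rt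
Reagents that add atoms: dimethyl (1-diazo-2-oxopropyl)phosphonate (SMILES: CC(=O)C(=[N+]=[N-])P(=O)(OC)OC)
Why: Ohira–Bestmann (Seyferth–Gilbert) homologation converts the aldehyde into the terminal alkyne under mild carbonate conditions, adding C14.

Step 13
Reactants: 17 (1R,2R,4aS)-1-(but-3-yn-1-yl)-1,2,5,5-tetramethyl-1,2,3,4,4a,5,6,7-octahydronaphthalene
Product: 19 (2E)-3-methyl-5-[(1R,2R,4aS)-1,2,5,5-tetramethyl-1,2,3,4,4a,5,6,7-octahydronaphthalen-1-yl]pent-2-en-1-ol, via alkenylalane 18 (not isolated)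
Conditions: AlMe3 (2.5 equiv), Cp2ZrCl2 (0.25 equiv), CH2Cl2, 0 °C to rt; then (CH2O)n, THF, 0 °C to rt
Reagents that add atoms: trimethylaluminium (SMILES: C[Al](C)C); paraformaldehyde as formaldehyde (SMILES: C=O)
Why: Negishi zirconium-catalysed carboalumination adds methyl (C16) and aluminium syn across the alkyne with methyl on the internal carbon, and hydroxymethylation of the alkenylalane with retention gives only the E allylic alcohol.

Step 14
Reactants: 19 (2E)-3-methyl-5-[(1R,2R,4aS)-1,2,5,5-tetramethyl-1,2,3,4,4a,5,6,7-octahydronaphthalen-1-yl]pent-2-en-1-ol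
Product: 20 (3R)-3-methyl-5-[(1R,2R,4aS)-1,2,5,5-tetramethyl-1,2,3,4,4a,5,6,7-octahydronaphthalen-1-yl]pentan-1-ol
Conditions: Ru(OAc)2[(S)-BINAP] (1 mol %), H2 (100 atm), MeOH–H2O (95:5), 20 °C
Reagents that add atoms: none
Why: Noyori asymmetric hydrogenation: the hydroxyl-bound Ru–(S)-BINAP catalyst reduces the (E)-allylic alcohol in the same sense that turns geraniol into (R)-citronellol, so C13 is set as R while the unfunctionalised ring alkene is left alone.

Step 15
Reactants: 20 (3R)-3-methyl-5-[(1R,2R,4aS)-1,2,5,5-tetramethyl-1,2,3,4,4a,5,6,7-octahydronaphthalen-1-yl]pentan-1-ol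
Product: 21 (3R)-3-methyl-5-[(1R,2R,4aS)-1,2,5,5-tetramethyl-1,2,3,4,4a,5,6,7-octahydronaphthalen-1-yl]pentanoic acid
Conditions: TEMPO (0.2 equiv), PhI(OAc)2 (2.2 equiv), MeCN–H2O (1:1), rt
Reagents that add atoms: water (SMILES: O)
Why: Oxoammonium (TEMPO) oxidation takes the primary alcohol through the aldehyde hydrate to the acid without touching the alkene or the non-epimerisable β-stereocentre C13.

Step 16
Reactants: 22 glycerol
Product: 23 1,3-bis[(tert-butyldimethylsilyl)oxy]propan-2-ol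
Conditions: TBSCl (2.05 equiv), imidazole, DMF, 0 °C
Reagents that add atoms: tert-butyldimethylsilyl chloride (SMILES: CC(C)(C)[Si](C)(C)Cl)
Why: Selective silylation: the two primary hydroxyls react far faster than the secondary one, which is left free for acylation.

Step 17
Reactants: 21 (3R)-3-methyl-5-[(1R,2R,4aS)-1,2,5,5-tetramethyl-1,2,3,4,4a,5,6,7-octahydronaphthalen-1-yl]pentanoic acid; 23 1,3-bis[(tert-butyldimethylsilyl)oxy]propan-2-ol
Product: 24 1,3-bis[(tert-butyldimethylsilyl)oxy]propan-2-yl (3R)-3-methyl-5-[(1R,2R,4aS)-1,2,5,5-tetramethyl-1,2,3,4,4a,5,6,7-octahydronaphthalen-1-yl]pentanoate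
Conditions: DCC (1.2 equiv), DMAP (0.2 equiv), CH2Cl2, 0 °C to rt
Reagents that add atoms: none
Why: Steglich esterification acylates the secondary hydroxyl via the acylpyridinium species under neutral conditions that leave the alkene and all stereocentres untouched.

Step 18
Reactants: 24 1,3-bis[(tert-butyldimethylsilyl)oxy]propan-2-yl (3R)-3-methyl-5-[(1R,2R,4aS)-1,2,5,5-tetramethyl-1,2,3,4,4a,5,6,7-octahydronaphthalen-1-yl]pentanoate
Product: 25 1,3-dihydroxypropan-2-yl (3R)-3-methyl-5-[(1R,2R,4aS)-1,2,5,5-tetramethyl-1,2,3,4,4a,5,6,7-octahydronaphthalen-1-yl]pentanoate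
Conditions: HF·pyridine, pyridine, THF, 0 °C; rapid chromatography
Reagents that add atoms: none
Why: Fluoride desilylation under mildly acidic, pyridine-buffered conditions removes both silyl ethers without the base-induced 2-to-1 acyl migration of the monoglyceride or acid-induced alkene migration.

## Compound list

1 | (R)-(+)-pulegone, (5R)-5-methyl-2-(propan-2-ylidene)cyclohexan-1-one | C[C@@H]1CCC(=C(C)C)C(=O)C1 | starting material
2 | allyltrimethylsilane | C=CC[Si](C)(C)C | starting material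
3 | (5R)-5-methyl-2-(2-methylpent-4-en-2-yl)cyclohexan-1-one, C-2 epimer mixture | O=C1C[C@H](C)CCC1C(C)(C)CC=C | intermediate
4 | (2S,5R)-5-methyl-2-(2-methylpent-4-en-2-yl)cyclohexan-1-one | O=C1C[C@H](C)CC[C@H]1C(C)(C)CC=C | intermediate
5 | lithium (3R,6S)-3-methyl-6-(2-methylpent-4-en-2-yl)cyclohex-1-en-1-olate (not isolated) | [Li]OC1=C[C@H](C)CC[C@H]1C(C)(C)CC=C | intermediate
6 | (3R,6S)-2,3-dimethyl-6-(2-methylpent-4-en-2-yl)cyclohexan-1-one, C-2 epimer mixture | O=C1C(C)[C@H](C)CC[C@H]1C(C)(C)CC=C | intermediate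
7 | methyl acrylate | C=CC(=O)OC | starting material
8 | methyl 3-[(1R,3S,6R)-1,6-dimethyl-3-(2-methylpent-4-en-2-yl)-2-oxocyclohexyl]propanoate | COC(=O)CC[C@@]1(C)C(=O)[C@H](C(C)(C)CC=C)CC[C@H]1C | intermediate
9 | (2R,3R,6S)-2-(3-hydroxypropyl)-2,3-dimethyl-6-(2-methylpent-4-en-2-yl)cyclohexan-1-ol, C-1 epimer mixture | OCCC[C@@]1(C)C(O)[C@H](C(C)(C)CC=C)CC[C@H]1C | intermediate
10 | (2R,3R,6S)-2-{3-[(tert-butyldiphenylsilyl)oxy]propyl}-2,3-dimethyl-6-(2-methylpent-4-en-2-yl)cyclohexan-1-ol, C-1 epimer mixture | CC(C)(C)[Si](OCCC[C@@]1(C)C(O)[C@H](C(C)(C)CC=C)CC[C@H]1C)(c1ccccc1)c1ccccc1 | intermediate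
11 | 9-{4-[(1S,3R,4R)-3-{3-[(tert-butyldiphenylsilyl)oxy]propyl}-2-hydroxy-3,4-dimethylcyclohexyl]-4-methylpentyl}-9-borabicyclo[3.3.1]nonane (not isolated) | CC(C)(C)[Si](OCCC[C@@]1(C)C(O)[C@H](C(C)(C)CCCB2C3CCCC2CCC3)CC[C@H]1C)(c1ccccc1)c1ccccc1 | intermediate
12 | 4-[(1S,3R,4R)-3-{3-[(tert-butyldiphenylsilyl)oxy]propyl}-2-hydroxy-3,4-dimethylcyclohexyl]-4-methylpentan-1-ol, carbinol epimer mixture | CC(C)(C)[Si](OCCC[C@@]1(C)C(O)[C@H](C(C)(C)CCCO)CC[C@H]1C)(c1ccccc1)c1ccccc1 | intermediate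
13 | 4-[(1S,3R,4R)-3-{3-[(tert-butyldiphenylsilyl)oxy]propyl}-3,4-dimethyl-2-oxocyclohexyl]-4-methylpentanal | CC(C)(C)[Si](OCCC[C@@]1(C)C(=O)[C@H](C(C)(C)CCC=O)CC[C@H]1C)(c1ccccc1)c1ccccc1 | intermediate
14 | tert-butyldiphenyl{3-[(1R,2R,4aS)-1,2,5,5-tetramethyl-1,2,3,4,4a,5,6,7-octahydronaphthalen-1-yl]propoxy}silane | CC(C)(C)[Si](OCCC[C@@]1(C)C2=CCCC(C)(C)[C@@H]2CC[C@H]1C)(c1ccccc1)c1ccccc1 | intermediate
15 | 3-[(1R,2R,4aS)-1,2,5,5-tetramethyl-1,2,3,4,4a,5,6,7-octahydronaphthalen-1-yl]propan-1-ol | OCCC[C@@]1(C)C2=CCCC(C)(C)[C@@H]2CC[C@H]1C | intermediate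
16 | 3-[(1R,2R,4aS)-1,2,5,5-tetramethyl-1,2,3,4,4a,5,6,7-octahydronaphthalen-1-yl]propanal | O=CCC[C@@]1(C)C2=CCCC(C)(C)[C@@H]2CC[C@H]1C | intermediate
17 | (1R,2R,4aS)-1-(but-3-yn-1-yl)-1,2,5,5-tetramethyl-1,2,3,4,4a,5,6,7-octahydronaphthalene | C#CCC[C@@]1(C)C2=CCCC(C)(C)[C@@H]2CC[C@H]1C | intermediate
18 | dimethyl{(1E)-2-methyl-4-[(1R,2R,4aS)-1,2,5,5-tetramethyl-1,2,3,4,4a,5,6,7-octahydronaphthalen-1-yl]but-1-en-1-yl}alumane (not isolated) | C[Al](C)/C=C(\C)CC[C@@]1(C)C2=CCCC(C)(C)[C@@H]2CC[C@H]1C | intermediate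
19 | (2E)-3-methyl-5-[(1R,2R,4aS)-1,2,5,5-tetramethyl-1,2,3,4,4a,5,6,7-octahydronaphthalen-1-yl]pent-2-en-1-ol | OC/C=C(\C)CC[C@@]1(C)C2=CCCC(C)(C)[C@@H]2CC[C@H]1C | intermediate
20 | (3R)-3-methyl-5-[(1R,2R,4aS)-1,2,5,5-tetramethyl-1,2,3,4,4a,5,6,7-octahydronaphthalen-1-yl]pentan-1-ol | C[C@H](CC[C@@]1(C)C2=CCCC(C)(C)[C@@H]2CC[C@H]1C)CCO | intermediate
21 | (3R)-3-methyl-5-[(1R,2R,4aS)-1,2,5,5-tetramethyl-1,2,3,4,4a,5,6,7-octahydronaphthalen-1-yl]pentanoic acid | C[C@H](CC[C@@]1(C)C2=CCCC(C)(C)[C@@H]2CC[C@H]1C)CC(=O)O | intermediate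
22 | glycerol | OCC(O)CO | starting material
23 | 1,3-bis[(tert-butyldimethylsilyl)oxy]propan-2-ol | CC(C)(C)[Si](C)(C)OCC(O)CO[Si](C)(C)C(C)(C)C | intermediate
24 | 1,3-bis[(tert-butyldimethylsilyl)oxy]propan-2-yl (3R)-3-methyl-5-[(1R,2R,4aS)-1,2,5,5-tetramethyl-1,2,3,4,4a,5,6,7-octahydronaphthalen-1-yl]pentanoate | C[C@H](CC[C@@]1(C)C2=CCCC(C)(C)[C@@H]2CC[C@H]1C)CC(=O)OC(CO[Si](C)(C)C(C)(C)C)CO[Si](C)(C)C(C)(C)C | intermediate
25 | 1,3-dihydroxypropan-2-yl (3R)-3-methyl-5-[(1R,2R,4aS)-1,2,5,5-tetramethyl-1,2,3,4,4a,5,6,7-octahydronaphthalen-1-yl]pentanoate | C[C@H](CC[C@@]1(C)C2=CCCC(C)(C)[C@@H]2CC[C@H]1C)CC(=O)OC(CO)CO | target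

## Step count and risks

Total step count: 18. Longest linear sequence: 17 (steps 1–15, 17 and 18; step 16 prepares the glycerol partner).

**Step 4 (Michael addition).** The hindered tetrasubstituted enolate may add slowly, the facial selectivity at C9 rests on axial attack alone, and the base could slowly epimerise C5 in the product. The fallback replaces the base-catalysed enolate addition with a neutral, auxiliary-controlled enamine Michael reaction. It sets out from 6: condensation with (R)-1-phenylethylamine (TiCl4, Et3N, toluene) gives the ketimine (3R,6S)-2,3-dimethyl-6-(2-methylpent-4-en-2-yl)-N-[(1R)-1-phenylethyl]cyclohexan-1-imine F1. Its secondary enamine tautomer adds to methyl acrylate 7 (THF, 50 °C) through a compact aza-ene-type transition state, on the face chosen by the auxiliary, which should be the same face as the intrinsic axial preference. This gives the adduct imine methyl 3-[(1R,3S,6R)-1,6-dimethyl-3-(2-methylpent-4-en-2-yl)-2-{[(1R)-1-phenylethyl]imino}cyclohexyl]propanoate F2. Aqueous acetic acid hydrolysis releases the amine and comes back to the route at 8.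

**Step 9 (McMurry coupling).** The ketone is flanked by a quaternary carbon and a carbon bearing a tert-alkyl group, so pinacol formation or deoxygenation may stall. The fallback closes ring A by aldol condensation and then removes the extra carbonyl. It sets out from 10: Dess–Martin oxidation gives the ketone (2R,3R,6S)-2-{3-[(tert-butyldiphenylsilyl)oxy]propyl}-2,3-dimethyl-6-(2-methylpent-4-en-2-yl)cyclohexan-1-one F3. Wacker oxidation of the allyl group (PdCl2, CuCl, O2, DMF–H2O) gives the 1,5-diketone (2R,3R,6S)-2-{3-[(tert-butyldiphenylsilyl)oxy]propyl}-2,3-dimethyl-6-(2-methyl-4-oxopentan-2-yl)cyclohexan-1-one F4. Intramolecular aldol condensation (KOH, MeOH, rt to 40 °C, kept mild to spare C5) gives the enone (4aS,7R,8R)-8-{3-[(tert-butyldiphenylsilyl)oxy]propyl}-4,4,7,8-tetramethyl-4,4a,5,6,7,8-hexahydronaphthalen-2(3H)-one F5. Ethane-1,2-dithiol with Zn(OTf)2 gives its ethane-1,2-diyl dithioketal (spiro-1,3-dithiolane at C2) F6. Raney Ni in EtOH removes sulfur with the double bond staying at C1=C10, and the sequence comes back to the route at 14.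

**Step 18 (final desilylation).** A 2-monoacylglycerol can shift its acyl group to a primary hydroxyl during deprotection or on silica. The fallback uses a different glycerol protecting group and a non-fluoride release. It sets out from 21: DCC/DMAP esterification with commercial cis-2-phenyl-1,3-dioxan-5-ol gives cis-2-phenyl-1,3-dioxan-5-yl (3R)-3-methyl-5-[(1R,2R,4aS)-1,2,5,5-tetramethyl-1,2,3,4,4a,5,6,7-octahydronaphthalen-1-yl]pentanoate F7. Heating with B(OH)3 in B(OEt)3 at 100 °C exchanges the benzylidene acetal for a glycerol borate, which water hydrolyses at rt, and the sequence comes back to the route at 25.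

## Further compounds

F1 | step 4 | (3R,6S)-2,3-dimethyl-6-(2-methylpent-4-en-2-yl)-N-[(1R)-1-phenylethyl]cyclohexan-1-imine, C-2 epimer mixture | CC1C(=N[C@H](C)c2ccccc2)[C@H](C(C)(C)CC=C)CC[C@H]1C
F2 | step 4 | methyl 3-[(1R,3S,6R)-1,6-dimethyl-3-(2-methylpent-4-en-2-yl)-2-{[(1R)-1-phenylethyl]imino}cyclohexyl]propanoate | COC(=O)CC[C@@]1(C)C(=N[C@H](C)c2ccccc2)[C@H](C(C)(C)CC=C)CC[C@H]1C
F3 | step 9 | (2R,3R,6S)-2-{3-[(tert-butyldiphenylsilyl)oxy]propyl}-2,3-dimethyl-6-(2-methylpent-4-en-2-yl)cyclohexan-1-one | CC(C)(C)[Si](OCCC[C@@]1(C)C(=O)[C@H](C(C)(C)CC=C)CC[C@H]1C)(c1ccccc1)c1ccccc1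
F4 | step 9 | (2R,3R,6S)-2-{3-[(tert-butyldiphenylsilyl)oxy]propyl}-2,3-dimethyl-6-(2-methyl-4-oxopentan-2-yl)cyclohexan-1-one | CC(C)(C)[Si](OCCC[C@@]1(C)C(=O)[C@H](C(C)(C)CC(C)=O)CC[C@H]1C)(c1ccccc1)c1ccccc1
F5 | step 9 | (4aS,7R,8R)-8-{3-[(tert-butyldiphenylsilyl)oxy]propyl}-4,4,7,8-tetramethyl-4,4a,5,6,7,8-hexahydronaphthalen-2(3H)-one | CC(C)(C)[Si](OCCC[C@@]1(C)C2=CC(=O)CC(C)(C)[C@@H]2CC[C@H]1C)(c1ccccc1)c1ccccc1
F6 | step 9 | ethane-1,2-diyl dithioketal (spiro-1,3-dithiolane at C2) of F5 | CC(C)(C)[Si](OCCC[C@@]1(C)C2=CC3(SCCS3)CC(C)(C)[C@@H]2CC[C@H]1C)(c1ccccc1)c1ccccc1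
F7 | step 18 | cis-2-phenyl-1,3-dioxan-5-yl (3R)-3-methyl-5-[(1R,2R,4aS)-1,2,5,5-tetramethyl-1,2,3,4,4a,5,6,7-octahydronaphthalen-1-yl]pentanoate | C[C@H](CC[C@@]1(C)C2=CCCC(C)(C)[C@@H]2CC[C@H]1C)CC(=O)O[C@H]1CO[C@@H](c2ccccc2)OC1
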